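**Plan**

Retrosynthesis: the two ester C–O bonds are cut first (O15–malonyl, then O18–senecioyl). The C13–C14 bond is then traced back to a 13E allylic alcohol. Last, C8–OH, C9–C10 and C4–C5 are cut, which opens rings B and A to a linear C20 chain.
Enabling feature: around rings A and B, C4, C5, C10, C9 and C8 follow one another like the alkene carbons of a regular head-to-tail tetraprenyl chain. Each methyl-bearing carbon (C4, C10, C8) is a potential tertiary cation. The oxygenated C18 is the equatorial C4 substituent, which corresponds to the E methyl of the chain terminus.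
Forward: geranylgeraniol is hydroxylated at its terminal E methyl and converted into the diphosphate. One enzymatic cascade then closes ring A, closes ring B and ends with water at C8.
The side-chain alkene is then reduced and the esters are attached, the senecioate at C18 first and the malonate at C15 last.
Stereochemistry: C4, C5, C10, C9 and C8 arise together. Their relative configuration comes from the three E alkenes and their absolute configuration from the ent chair–chair fold required of the cyclase. C13 is set by hydrogenation with Ru(OAc)2[(R)-BINAP].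

Key step: step 7

Remark: from step 7 on, and in the discussion of that step, labdane numbering is used. Chain atoms C14, C15, C16, C10, C11, C6, C7 and C1 become C3, C4, C18, C5, C10, C9, C8 and C15. Diphosphates are drawn as free acids but would be handled as ammonium salts.

Step 1
Reactants: 1 (2E,6E,10E)-geranylgeraniol
Product: 2 (2E,6E,10E)-geranylgeranyl acetate
Conditions: Ac2O, pyridine, DMAP (cat.), CH2Cl2, 0 °C to rt
Reagents that add atoms: acetic anhydride, CC(=O)OC(C)=O
Why: DMAP-catalysed O-acetylation masks the alcohol, and the allylic acetate also makes the C2=C3 alkene less reactive toward the oxidant of the next step.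

Step 2
Reactants: 2 (2E,6E,10E)-geranylgeranyl acetate
Product: 3 (2E,6E,10E,14E)-16-hydroxygeranylgeranyl acetate
Conditions: SeO2 (cat.), t-BuOOH, salicylic acid (cat.), CH2Cl2, 0 °C to rt, stopped before full conversion
Reagents that add atoms: tert-butyl hydroperoxide, CC(C)(C)OO (oxygen relayed through selenium dioxide, O=[Se]=O)
Why: The catalytic SeO2/t-BuOOH allylic oxidation (ene reaction, then 2,3-sigmatropic shift) prefers the unhindered gem-dimethyl terminus and oxidises only the methyl trans to the chain, which fixes the 14E geometry that later becomes the C4 configuration.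

Step 3
Reactants: 3 (2E,6E,10E,14E)-16-hydroxygeranylgeranyl acetate
Product: 4 (2E,6E,10E,14E)-16-(tert-butyldimethylsilyloxy)geranylgeranyl acetate
Conditions: TBSCl, imidazole, CH2Cl2, 0 °C to rt
Reagents that add atoms: tert-butyldimethylsilyl chloride, CC(C)(C)[Si](C)(C)Cl
Why: Imidazole-promoted silylation of a primary allylic alcohol gives an ether that survives methanolysis, chlorination and displacement and can later be removed by fluoride without acid.

Step 4
Reactants: 4 (2E,6E,10E,14E)-16-(tert-butyldimethylsilyloxy)geranylgeranyl acetate
Product: 5 (2E,6E,10E,14E)-16-(tert-butyldimethylsilyloxy)geranylgeraniol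
Conditions: K2CO3 (cat.), MeOH, 0 °C to rt
Reagents that add atoms: none
Why: Base-catalysed transesterification with methanol removes the acetate and leaves the silyl ether and all four alkene geometries untouched.

Step 5
Reactants: 5 (2E,6E,10E,14E)-16-(tert-butyldimethylsilyloxy)geranylgeraniol
Product: 6 (2E,6E,10E,14E)-16-(tert-butyldimethylsilyloxy)geranylgeranyl chloride
Conditions: NCS, Me2S, CH2Cl2, −30 °C to 0 °C
Reagents that add atoms: N-chlorosuccinimide, O=C1CCC(=O)N1Cl
Why: In the Corey–Kim chlorination, chloride displaces the alkoxysulfonium group by SN2 under neutral conditions, so allylic transposition and E/Z scrambling should not occur.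

Step 6
Reactants: 6 (2E,6E,10E,14E)-16-(tert-butyldimethylsilyloxy)geranylgeranyl chloride
Product: 8 (2E,6E,10E,14E)-16-hydroxygeranylgeranyl diphosphate, via 16-silyloxygeranylgeranyl diphosphate 7 (not isolated)
Conditions: (Bu4N)3HP2O7, MeCN, rt; then TBAF (THF), rt; Dowex 50WX8 (NH4+ form), NH4HCO3 buffer; cellulose chromatography
Reagents that add atoms: tris(tetrabutylammonium) hydrogen diphosphate, CCCC[N+](CCCC)(CCCC)CCCC.CCCC[N+](CCCC)(CCCC)CCCC.CCCC[N+](CCCC)(CCCC)CCCC.OP(=O)([O-])OP(=O)([O-])[O-]
Why: SN2 displacement of a primary allylic chloride by the soluble diphosphate salt is the standard entry to prenyl diphosphates, and fluoride then cleaves the primary silyl ether in the same basic, aprotic medium in which the acid-labile allylic diphosphate is stable.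

Step 7
Reactants: 8 (2E,6E,10E,14E)-16-hydroxygeranylgeranyl diphosphate
Product: 9 ent-8,18-dihydroxycopalyl diphosphate, (4S,5S,8S,9S,10R,13E)
Conditions: class 2 diterpene cyclase (recombinant, purified; enzyme and variant are chosen by screening for 9), HEPES pH 7.5, KCl, MgCl2 (0.1 mM), glycerol, dithiothreitol, 30 °C, slow feed of 8; octadecyl-silica cartridge
Reagents that add atoms: water, O
Why: Proposed new method: the middle aspartic acid of the DXDD motif protonates C3, the developing C4 cation is intercepted by the C5=C10 alkene and the C10 cation by the C9=C8 alkene, and the water molecule that reaches C8 once a base-positioning residue is replaced ends the cascade as the tertiary alcohol. The closest known reaction is the conversion of unsubstituted geranylgeranyl diphosphate into ent-8-hydroxycopalyl diphosphate by variants of class 2 diterpene cyclases, whereas a 16-hydroxylated chain has not been described as a substrate of this enzyme class. Ring A closes 6-endo-trig through C4–C5 and ring B closes 6-endo-trig through C9–C10, each with Markovnikov placement of the charge on the methyl-bearing carbon and each through a chair. Because every addition is anti, alkene geometry becomes relative configuration: the E C3=C4 alkene keeps CH2OH antiperiplanar to C2 and hence equatorial at C4 (4S, C18), the E C5=C10 alkene sets H-5 trans to C20 (5S, 10R), and the E C9=C8 alkene gives the equatorial side chain at C9 (9S) and, with water arriving antiperiplanar to the new C9–C10 bond, the equatorial hydroxyl at C8 (8S), while the absolute sense of all five centres is dictated by the ent chair–chair fold that the active site enforces. The step needs protonation at the terminal alkene, although the allylic oxygen makes it the least basic of the three nucleophilic alkenes, and it needs a stop after two rings; the first is secured by the diphosphate anchor, which places only C3=C4 at the acid, and the second by the pocket and by the electron-poor C13=C14 alkene next to the diphosphate. The free hydroxyl is chosen because it is smaller than any ether and less electron-withdrawing than any ester, and the slower turnover to be expected would be met by high enzyme loading, by extending the screen to correspondingly mutated orthologues of the best hit and by second-shell mutations around the C18 site.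

Step 8
Reactants: 9 ent-8,18-dihydroxycopalyl diphosphate
Product: 10 ent-labd-13E-ene-8,15,18-triol, (4S,5S,8S,9S,10R)
Conditions: calf intestinal alkaline phosphatase, Tris·HCl pH 8.5, MgCl2, 37 °C; extraction with EtOAc
Reagents that add atoms: none
Why: Enzymatic phosphate hydrolysis proceeds with P–O cleavage at mildly basic pH, so the allylic C15–O bond, the 13E alkene and the acid-sensitive tertiary alcohol should stay intact.

Step 9
Reactants: 10 ent-labd-13E-ene-8,15,18-triol
Product: 11 (13S)-ent-labdane-8,15,18-triol, (4S,5S,8S,9S,10R,13S)
Conditions: Ru(OAc)2[(R)-BINAP] (1 mol %), H2 (100 atm), MeOH, 25 °C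
Reagents that add atoms: none
Why: In this Noyori hydroxyl-directed asymmetric hydrogenation of an E trisubstituted allylic alcohol, the (R)-BINAP complex delivers hydrogen to the face that turns geraniol into (S)-citronellol, which here corresponds to 13S, and catalyst control is expected because the ring stereocentres are remote.

Step 10
Reactants: 11 (13S)-ent-labdane-8,15,18-triol
Product: 12 (13S)-15-(tert-butyldiphenylsilyloxy)-ent-labdane-8,18-diol
Conditions: TBDPSCl (1.05 equiv), imidazole, CH2Cl2, −10 °C to 0 °C
Reagents that add atoms: tert-butyldiphenylsilyl chloride, CC(C)(C)[Si](Cl)(c1ccccc1)c1ccccc1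
Why: This sterically differentiated silylation should work because the bulky chlorosilane reacts much faster with the unhindered C15 primary alcohol than with the neopentyl-type C18 hydroxyl next to quaternary C4, and not with the tertiary C8 hydroxyl.

Step 11
Reactants: 12 (13S)-15-(tert-butyldiphenylsilyloxy)-ent-labdane-8,18-diol; 13 3-methylbut-2-enoyl chloride
Product: 14 (13S)-15-(tert-butyldiphenylsilyloxy)-8-hydroxy-ent-labdan-18-yl 3-methylbut-2-enoate
Conditions: 13, pyridine, DMAP (cat.), CH2Cl2, 0 °C to rt
Reagents that add atoms: 3-methylbut-2-enoyl chloride (13), CC(C)=CC(=O)Cl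
Why: DMAP-catalysed acylation reaches the only free primary alcohol, pyridine rather than a trialkylamine is the base so that the vinylketene pathway to the deconjugated ester is held back, and the hindered tertiary C8 hydroxyl stays free.

Step 12
Reactants: 14 (13S)-15-(tert-butyldiphenylsilyloxy)-8-hydroxy-ent-labdan-18-yl 3-methylbut-2-enoate
Product: 15 (13S)-8,15-dihydroxy-ent-labdan-18-yl 3-methylbut-2-enoate
Conditions: TBAF, AcOH, THF, rt
Reagents that add atoms: none
Why: Fluoride-induced desilylation buffered with acetic acid frees the C15 alcohol without ester cleavage or elimination of the tertiary alcohol.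

Step 13
Reactants: 15 (13S)-8,15-dihydroxy-ent-labdan-18-yl 3-methylbut-2-enoate; 16 2,2-dimethyl-1,3-dioxane-4,6-dione (Meldrum's acid)
Product: 17 target, (13S)-8-hydroxy-18-(3-methylbut-2-enoyloxy)-ent-labdan-15-yl hydrogen malonate
Conditions: 16 (1.1 equiv), toluene, 85 °C
Reagents that add atoms: 2,2-dimethyl-1,3-dioxane-4,6-dione (16), CC1(C)OC(=O)CC(=O)O1
Why: In the thermal alcoholysis of Meldrum's acid the primary alcohol opens the dioxanedione with loss of acetone and gives the malonic half ester directly, while the tertiary C8 hydroxyl is too hindered to compete and the temperature stays below that of decarboxylation.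

**Compound list**

1 | (2E,6E,10E)-geranylgeraniol | CC(C)=CCC/C(C)=C/CC/C(C)=C/CC/C(C)=C/CO | starting material
2 | (2E,6E,10E)-geranylgeranyl acetate | CC(C)=CCC/C(C)=C/CC/C(C)=C/CC/C(C)=C/COC(C)=O | intermediate
3 | (2E,6E,10E,14E)-16-hydroxygeranylgeranyl acetate | OC/C(C)=C/CC/C(C)=C/CC/C(C)=C/CC/C(C)=C/COC(C)=O | intermediate
4 | (2E,6E,10E,14E)-16-(tert-butyldimethylsilyloxy)geranylgeranyl acetate | CC(C)(C)[Si](C)(C)OC/C(C)=C/CC/C(C)=C/CC/C(C)=C/CC/C(C)=C/COC(C)=O | intermediate
5 | (2E,6E,10E,14E)-16-(tert-butyldimethylsilyloxy)geranylgeraniol | CC(C)(C)[Si](C)(C)OC/C(C)=C/CC/C(C)=C/CC/C(C)=C/CC/C(C)=C/CO | intermediate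
6 | (2E,6E,10E,14E)-16-(tert-butyldimethylsilyloxy)geranylgeranyl chloride | CC(C)(C)[Si](C)(C)OC/C(C)=C/CC/C(C)=C/CC/C(C)=C/CC/C(C)=C/CCl | intermediate
7 | (2E,6E,10E,14E)-16-(tert-butyldimethylsilyloxy)geranylgeranyl diphosphate (not isolated) | CC(C)(C)[Si](C)(C)OC/C(C)=C/CC/C(C)=C/CC/C(C)=C/CC/C(C)=C/COP(=O)(O)OP(=O)(O)O | intermediate
8 | (2E,6E,10E,14E)-16-hydroxygeranylgeranyl diphosphate | OC/C(C)=C/CC/C(C)=C/CC/C(C)=C/CC/C(C)=C/COP(=O)(O)OP(=O)(O)O | intermediate
9 | ent-8,18-dihydroxycopalyl diphosphate, (4S,5S,8S,9S,10R,13E); trans-decalin with C19, C20 and C17 axial on one face and with the C18 hydroxymethyl, the 8-OH and the C9 side chain equatorial | OC[C@@]1(C)CCC[C@]2(C)[C@@H]1CC[C@](C)(O)[C@H]2CC/C(C)=C/COP(=O)(O)OP(=O)(O)O | intermediate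
10 | ent-labd-13E-ene-8,15,18-triol, (4S,5S,8S,9S,10R) | OC[C@@]1(C)CCC[C@]2(C)[C@@H]1CC[C@](C)(O)[C@H]2CC/C(C)=C/CO | intermediate
11 | (13S)-ent-labdane-8,15,18-triol, (4S,5S,8S,9S,10R,13S) | OC[C@@]1(C)CCC[C@]2(C)[C@@H]1CC[C@](C)(O)[C@H]2CC[C@H](C)CCO | intermediate
12 | (13S)-15-(tert-butyldiphenylsilyloxy)-ent-labdane-8,18-diol | OC[C@@]1(C)CCC[C@]2(C)[C@@H]1CC[C@](C)(O)[C@H]2CC[C@H](C)CCO[Si](c3ccccc3)(c4ccccc4)C(C)(C)C | intermediate
13 | 3-methylbut-2-enoyl chloride | CC(C)=CC(=O)Cl | starting material
14 | (13S)-15-(tert-butyldiphenylsilyloxy)-8-hydroxy-ent-labdan-18-yl 3-methylbut-2-enoate | CC(C)=CC(=O)OC[C@@]1(C)CCC[C@]2(C)[C@@H]1CC[C@](C)(O)[C@H]2CC[C@H](C)CCO[Si](c3ccccc3)(c4ccccc4)C(C)(C)C | intermediate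
15 | (13S)-8,15-dihydroxy-ent-labdan-18-yl 3-methylbut-2-enoate | CC(C)=CC(=O)OC[C@@]1(C)CCC[C@]2(C)[C@@H]1CC[C@](C)(O)[C@H]2CC[C@H](C)CCO | intermediate
16 | 2,2-dimethyl-1,3-dioxane-4,6-dione | CC1(C)OC(=O)CC(=O)O1 | starting material
17 | (4S,5S,8S,9S,10R,13S)-8-hydroxy-18-(3-methylbut-2-enoyloxy)-ent-labdan-15-yl hydrogen malonate | CC(C)=CC(=O)OC[C@@]1(C)CCC[C@]2(C)[C@@H]1CC[C@](C)(O)[C@H]2CC[C@H](C)CCOC(=O)CC(=O)O | target

**Step count and risks**

Total step count: 13. Longest linear sequence: 13 steps, from 1 to 17. Compounds 13 and 16 are bought.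

**Step 7.**
- What may go wrong: the cyclase may not turn over 8, either because the allylic oxygen makes the terminal alkene too weakly basic or because the pocket rejects the hydroxyl. The allylic alcohol may ionise at the catalytic acid. The C8 cation may lose a proton before water arrives.
- Fallback: the C18 oxygen is brought in after the cyclisation instead of before it, and every stage is a known reaction type.
- Setting out from 1, Corey–Kim chlorination (NCS, Me2S) gives (2E,6E,10E)-geranylgeranyl chloride F1. Displacement with (Bu4N)3HP2O7 in MeCN gives geranylgeranyl diphosphate F2.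
- A class 2 diterpene cyclase variant, taken from a screening panel for the required stereoisomer, converts this native substrate into ent-8-hydroxycopalyl diphosphate F3. Alkaline phosphatase then releases ent-labd-13E-ene-8,15-diol F4.
- Whole-cell hydroxylation with a filamentous fungus follows. Cunninghamella and Mucor strains are known to oxidise sclareol and related labdan-8-ols at the equatorial C4 methyl and at C3.
- This leads to triol 10, where the route is rejoined before step 9. Strain screening and separation from the C3-hydroxylated isomer must be expected.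

**Step 6.**
- What may go wrong: hydrolysis or elimination of the allylic chloride, incomplete silyl cleavage, or loss of the amphiphilic diphosphate in a work-up that has to remove two tetrabutylammonium reagents.
- Fallback: the hydroxyl is unmasked before phosphorus is introduced, so no protecting-group chemistry is done on a diphosphate.
- Setting out from 6, HF·pyridine in THF at 0 °C gives (2E,6E,10E,14E)-16-hydroxygeranylgeranyl chloride F5.
- This chloro alcohol is treated directly with (Bu4N)3HP2O7 in MeCN, the way (E)-4-hydroxy-3-methylbut-2-enyl diphosphate is made from its chloro alcohol. After ion exchange this gives 8.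

**Step 10.**
- What may go wrong: poor site selectivity between the two primary hydroxyls, with silylation at C18 or at both positions.
- Fallback: the two alcohols are told apart by oxidation state while the alkene is still present.
- Setting out from 10, MnO2 in CH2Cl2 oxidises only the allylic alcohol and gives (13E)-8,18-dihydroxy-ent-labd-13-en-15-al F6.
- The one remaining primary alcohol is acylated with 13 (pyridine, DMAP) to give (13E)-8-hydroxy-15-oxo-ent-labd-13-en-18-yl 3-methylbut-2-enoate F7.
- Iminium-catalysed transfer hydrogenation follows, with a Hantzsch ester and one enantiomer of 2-tert-butyl-3-methylimidazolidin-4-one trichloroacetate. The catalyst enantiomer would be fixed on a model enal so that 13S results.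
- This reduction touches only the enal alkene, tolerates E/Z isomerisation of the enal and leaves the senecioate alone, since an ester forms no iminium ion. It gives (13S)-8-hydroxy-15-oxo-ent-labdan-18-yl 3-methylbut-2-enoate F8.
- NaBH4 in MeOH at 0 °C then gives 15, so steps 9 to 12 are bypassed.

**Further compounds**

F1 | step 7 | (2E,6E,10E)-geranylgeranyl chloride | CC(C)=CCC/C(C)=C/CC/C(C)=C/CC/C(C)=C/CCl
F2 | step 7 | (2E,6E,10E)-geranylgeranyl diphosphate | CC(C)=CCC/C(C)=C/CC/C(C)=C/CC/C(C)=C/COP(=O)(O)OP(=O)(O)O
F3 | step 7 | ent-8-hydroxycopalyl diphosphate, (5R,8S,9S,10R,13E) | CC1(C)CCC[C@]2(C)[C@@H]1CC[C@](C)(O)[C@H]2CC/C(C)=C/COP(=O)(O)OP(=O)(O)O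
F4 | step 7 | ent-labd-13E-ene-8,15-diol, (5R,8S,9S,10R) | CC1(C)CCC[C@]2(C)[C@@H]1CC[C@](C)(O)[C@H]2CC/C(C)=C/CO
F5 | step 6 | (2E,6E,10E,14E)-16-hydroxygeranylgeranyl chloride | OC/C(C)=C/CC/C(C)=C/CC/C(C)=C/CC/C(C)=C/CCl
F6 | step 10 | (13E)-8,18-dihydroxy-ent-labd-13-en-15-al | OC[C@@]1(C)CCC[C@]2(C)[C@@H]1CC[C@](C)(O)[C@H]2CC/C(C)=C/C=O
F7 | step 10 | (13E)-8-hydroxy-15-oxo-ent-labd-13-en-18-yl 3-methylbut-2-enoate | CC(C)=CC(=O)OC[C@@]1(C)CCC[C@]2(C)[C@@H]1CC[C@](C)(O)[C@H]2CC/C(C)=C/C=O
F8 | step 10 | (13S)-8-hydroxy-15-oxo-ent-labdan-18-yl 3-methylbut-2-enoate | CC(C)=CC(=O)OC[C@@]1(C)CCC[C@]2(C)[C@@H]1CC[C@](C)(O)[C@H]2CC[C@H](C)CC=O
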